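The flavanone is cut across ring C at C3–C4 and O1–C8a. This gives an enantiopure β-oxido alkyllithium (O1–C2–C3 with the catechol ring) and a ring-A Weinreb amide in which C8a carries fluorine. The key step exploits the lone ring-A hydrogen H8, which sits between C8a and the C7 oxygen. After C3 adds to the amide carbon C4, lithiation at C8 and loss of fluoride give a C8–C8a aryne that the C2 alkoxide captures at C8a, closing ring C while the latent ketone stays masked. C2 comes from a CBS-reduced chlorohydrin; the C6 dienyl chain comes from (S)-citronellal by a tosylhydrazone cross-coupling.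

Key step: step 8

Remark: building blocks 1, 4 and 10 are taken as purchasable. Atoms are numbered as in a flavanone (O1, C2, C3, C4, C4a, C5 to C8, C8a; ring A = benzo ring, ring B = catechol ring, ring C = pyranone ring) and the side chain as C1'' to C8''.

Step 1
Reactants: 1 5-fluororesorcinol (5-fluorobenzene-1,3-diol)
Product: 2 5-fluoro-2-iodobenzene-1,3-diol
Conditions: I2, NaHCO3, H2O, 0 °C to rt
Reagents that add atoms: iodine, II
Why: Electrophilic aromatic iodination should take place at the carbon between the two hydroxyl groups, which is ortho to both and para to fluorine, as resorcinol and 5-substituted resorcinols do under aqueous hydrogencarbonate; no stereocentre is involved.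

Step 2
Reactants: 2 5-fluoro-2-iodobenzene-1,3-diol
Product: 3 5-fluoro-2-iodo-1,3-bis(methoxymethoxy)benzene
Conditions: MOMCl, i-Pr2NEt, CH2Cl2, 0 °C to rt
Reagents that add atoms: chloromethyl methyl ether, COCCl
Why: Twofold O-alkylation of the phenols (Williamson-type acetal formation) installs base-stable groups that later direct lithiation and survive organolithium reagents.

Step 3
Reactants: 4 (S)-citronellal ((3S)-3,7-dimethyloct-6-enal)
Product: 5 N'-[(1E,3S)-3,7-dimethyloct-6-en-1-ylidene]-4-methylbenzenesulfonohydrazide (citronellal tosylhydrazone)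
Conditions: TsNHNH2, MeOH, rt
Reagents that add atoms: p-toluenesulfonyl hydrazide, Cc1ccc(cc1)S(=O)(=O)NN
Why: Acid-free hydrazone condensation avoids the carbonyl-ene cyclisation of citronellal, and the C3 stereocentre is β to the carbonyl and cannot epimerise.

Step 4
Reactants: 3 5-fluoro-2-iodo-1,3-bis(methoxymethoxy)benzene; 5 citronellal tosylhydrazone
Product: 7 5-fluoro-1,3-bis(methoxymethoxy)-2-[(1E,3S)-3,7-dimethylocta-1,6-dien-1-yl]benzene, via diazoalkane 6 (not isolated)
Conditions: Pd2(dba)3 (2.5 mol %), XPhos (10 mol %), LiOtBu, 1,4-dioxane, 100 °C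
Reagents that add atoms: none
Why: Palladium-catalysed cross-coupling of an aryl halide with an N-tosylhydrazone (Barluenga coupling): base converts 5 into diazoalkane 6, the arylpalladium iodide (divalent palladium) formed from 3 and the zerovalent catalyst gives a carbene that inserts into the aryl–Pd bond, and syn β-hydride elimination, possible only toward C2'', should give the (E)-C1''=C2'' alkene while the C3'' stereocentre is not touched.

Step 5
Reactants: 7 5-fluoro-1,3-bis(methoxymethoxy)-2-[(1E,3S)-3,7-dimethylocta-1,6-dien-1-yl]benzene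
Product: 9 6-fluoro-N-methoxy-2,4-bis(methoxymethoxy)-N-methyl-3-[(1E,3S)-3,7-dimethylocta-1,6-dien-1-yl]benzamide, via aryllithium 8 (not isolated)
Conditions: LiN(i-Pr)2 (LDA), THF, −78 °C; then ClC(O)N(OMe)Me, −78 °C to rt
Reagents that add atoms: N-methoxy-N-methylcarbamoyl chloride, CON(C)C(=O)Cl
Why: Directed ortho-lithiation at one of the two equivalent ring hydrogens (each flanked by fluorine and a methoxymethoxy group) gives 8, which is acylated at −78 °C, below the temperature at which it loses LiF, to give the Weinreb amide in one step; the amide base does not add to the styrene.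

Step 6
Reactants: 10 2-chloro-1-(3,4-dihydroxyphenyl)ethan-1-one
Product: 11 1-[3,4-bis(methoxymethoxy)phenyl]-2-chloroethan-1-one
Conditions: MOMCl (excess, added first), i-Pr2NEt, CH2Cl2, 0 °C to rt
Reagents that add atoms: chloromethyl methyl ether, COCCl
Why: O-alkylation of the catechol with the far more reactive chloromethyl ether should outrun self-alkylation by the α-chloroketone under the weak amine base.

Step 7
Reactants: 11 1-[3,4-bis(methoxymethoxy)phenyl]-2-chloroethan-1-one
Product: 12 (1R)-1-[3,4-bis(methoxymethoxy)phenyl]-2-chloroethan-1-ol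
Conditions: (R)-2-methyl-CBS-oxazaborolidine (10 mol %), BH3·SMe2, THF, 0 °C; MeOH quench
Reagents that add atoms: none
Why: Corey–Bakshi–Shibata reduction in which aryl acts as the large and chloromethyl as the small substituent, so the (R)-catalyst should deliver hydride to the Si face and set the carbinol centre as (R), the centre that becomes C2.

Step 8
Reactants: 12 (1R)-1-[3,4-bis(methoxymethoxy)phenyl]-2-chloroethan-1-ol; 9 ring-A Weinreb amide
Product: 17 (2S)-2-[3,4-bis(methoxymethoxy)phenyl]-6-[(1E,3S)-3,7-dimethylocta-1,6-dien-1-yl]-5,7-bis(methoxymethoxy)chroman-4-one, via dilithio reagent 13 (not isolated), via tetrahedral adduct 14 (not isolated), via aryne 15 (not isolated), via aryllithium 16 (not isolated)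
Conditions: 12 (1.15 equiv), n-BuLi, THF, −78 °C; lithium 4,4'-di-tert-butylbiphenylide (stock solution, to a just persistent green), −78 °C; 9, −78 °C; lithium 2,2,6,6-tetramethylpiperidide (stock solution), −78 to −20 °C; AcOH, −78 °C
Reagents that add atoms: none
Why: Deprotonation of 12 and reductive lithiation of its C–Cl bond give the β-oxido alkyllithium 13, whose carbanion (C3) adds to the amide carbonyl (C4) of 9 to give the chelated tetrahedral adduct 14; the lithium amide then removes H8, the only ring-A hydrogen, flanked by fluorine on C8a and the methoxymethoxy group on C7, loss of LiF on warming gives the C8–C8a aryne 15, the C2 alkoxide O1 adds to C8a to give aryllithium 16, and acetic acid protonates C8 and collapses the hemiaminal to the C4 ketone. The sequence joins a Weinreb ketone synthesis with a β-oxido organolithium to the classical anionic aryne etherification that turns 3-(3-fluoroaryl)propan-1-olates into chromans. Ring C closes by 6-exo-dig attack of O1 on the aryne, the only ring size the C2–C3–C4–C4a tether allows. No stereocentre is created in the product: C2 is carried over from 12 with retention because the C2–O1 bond is never broken, the C4 hemiaminal centre vanishes on work-up, and C3'' is remote. The step needs addition at C4 to be faster than proton abstraction at C8 (cold, chelating Weinreb amide), loss of fluoride and not of the C7 alkoxide (fluoride is the far better leaving group), and attack at C8a, not C8 (the tether, reinforced by the C7 alkoxy group, which polarises the aryne so that the carbanion develops at C8 next to oxygen). Because C4 stays a tetrahedral alkoxide until the acidic quench, the ketone never meets base, so retro-aldol cleavage, enolisation and β-elimination of O1, which would erase C2, have no pathway.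

Step 9
Reactants: 17 tetrakis(methoxymethyl) flavanone
Product: 19 (2S)-2-(3,4-dihydroxyphenyl)-6-[(1E,3S)-3,7-dimethylocta-1,6-dien-1-yl]-5,7-dihydroxychroman-4-one, via tetrakis(trimethylsilyl) ether 18 (not isolated)
Conditions: TMSOTf, 2,2'-bipyridyl (excess), CH2Cl2, 0 °C to rt; then H2O, THF, rt
Reagents that add atoms: none
Why: The bipyridyl-buffered silyl triflate should convert the four aryl methoxymethyl ethers into aryl silyl ethers 18, which water hydrolyses, so that no free Brønsted acid is present to open ring C at C2 or to turn the ortho-hydroxystyrene into a quinone methide that the C6''–C7'' alkene would trap.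

Compound list
1 | 5-fluororesorcinol (5-fluorobenzene-1,3-diol) | Oc1cc(O)cc(F)c1 | starting material
2 | 5-fluoro-2-iodobenzene-1,3-diol | Oc1cc(F)cc(O)c1I | intermediate
3 | 5-fluoro-2-iodo-1,3-bis(methoxymethoxy)benzene | COCOc1cc(F)cc(OCOC)c1I | intermediate
4 | (S)-citronellal, (3S)-3,7-dimethyloct-6-enal | CC(C)=CCC[C@H](C)CC=O | starting material
5 | N'-[(1E,3S)-3,7-dimethyloct-6-en-1-ylidene]-4-methylbenzenesulfonohydrazide | CC(C)=CCC[C@H](C)C/C=N/NS(=O)(=O)c1ccc(C)cc1 | intermediate
6 | (6S)-8-diazo-2,6-dimethyloct-2-ene | CC(C)=CCC[C@H](C)CC=[N+]=[N-] | intermediate (not isolated)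
7 | 5-fluoro-1,3-bis(methoxymethoxy)-2-[(1E,3S)-3,7-dimethylocta-1,6-dien-1-yl]benzene | CC(C)=CCC[C@H](C)/C=C/c1c(OCOC)cc(F)cc1OCOC | intermediate
8 | 6-fluoro-2,4-bis(methoxymethoxy)-3-[(1E,3S)-3,7-dimethylocta-1,6-dien-1-yl]phenyllithium | CC(C)=CCC[C@H](C)/C=C/c1c(OCOC)cc(F)c([Li])c1OCOC | intermediate (not isolated)
9 | 6-fluoro-N-methoxy-2,4-bis(methoxymethoxy)-N-methyl-3-[(1E,3S)-3,7-dimethylocta-1,6-dien-1-yl]benzamide | CC(C)=CCC[C@H](C)/C=C/c1c(OCOC)cc(F)c(C(=O)N(C)OC)c1OCOC | intermediate
10 | 2-chloro-1-(3,4-dihydroxyphenyl)ethan-1-one | O=C(CCl)c1ccc(O)c(O)c1 | starting material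
11 | 1-[3,4-bis(methoxymethoxy)phenyl]-2-chloroethan-1-one | O=C(CCl)c1ccc(OCOC)c(OCOC)c1 | intermediate
12 | (1R)-1-[3,4-bis(methoxymethoxy)phenyl]-2-chloroethan-1-ol | ClC[C@@H](c1ccc(OCOC)c(OCOC)c1)O | intermediate
13 | lithium (1S)-1-[3,4-bis(methoxymethoxy)phenyl]-2-lithioethan-1-olate (same spatial arrangement as 12) | [Li]C[C@@H](c1ccc(OCOC)c(OCOC)c1)O[Li] | intermediate (not isolated)
14 | dilithium (3S)-3-[3,4-bis(methoxymethoxy)phenyl]-1-{6-fluoro-2,4-bis(methoxymethoxy)-3-[(1E,3S)-3,7-dimethylocta-1,6-dien-1-yl]phenyl}-1-[methoxy(methyl)amino]propane-1,3-diolate (C1 unassigned) | CC(C)=CCC[C@H](C)/C=C/c1c(OCOC)cc(F)c(C(O[Li])(N(C)OC)C[C@@H](c2ccc(OCOC)c(OCOC)c2)O[Li])c1OCOC | intermediate (not isolated)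
15 | aryne from 14 by loss of H8 and the C8a fluorine (C8–C8a didehydroarene, dilithium diolate) | CC(C)=CCC[C@H](C)/C=C/C1=C(OCOC)C#CC(C(O[Li])(N(C)OC)C[C@@H](c2ccc(OCOC)c(OCOC)c2)O[Li])=C1OCOC | intermediate (not isolated)
16 | lithium (2S)-2-[3,4-bis(methoxymethoxy)phenyl]-8-lithio-4-[methoxy(methyl)amino]-5,7-bis(methoxymethoxy)-6-[(1E,3S)-3,7-dimethylocta-1,6-dien-1-yl]chroman-4-olate (C4 unassigned) | CC(C)=CCC[C@H](C)/C=C/c1c(OCOC)c([Li])c2c(c1OCOC)C(O[Li])(N(C)OC)C[C@@H](c1ccc(OCOC)c(OCOC)c1)O2 | intermediate (not isolated)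
17 | (2S)-2-[3,4-bis(methoxymethoxy)phenyl]-6-[(1E,3S)-3,7-dimethylocta-1,6-dien-1-yl]-5,7-bis(methoxymethoxy)chroman-4-one | CC(C)=CCC[C@H](C)/C=C/c1c(OCOC)cc2c(c1OCOC)C(=O)C[C@@H](c1ccc(OCOC)c(OCOC)c1)O2 | intermediate
18 | (2S)-2-[3,4-bis(trimethylsilyloxy)phenyl]-6-[(1E,3S)-3,7-dimethylocta-1,6-dien-1-yl]-5,7-bis(trimethylsilyloxy)chroman-4-one | CC(C)=CCC[C@H](C)/C=C/c1c(O[Si](C)(C)C)cc2c(c1O[Si](C)(C)C)C(=O)C[C@@H](c1ccc(O[Si](C)(C)C)c(O[Si](C)(C)C)c1)O2 | intermediate (not isolated)
19 | (2S)-2-(3,4-dihydroxyphenyl)-6-[(1E,3S)-3,7-dimethylocta-1,6-dien-1-yl]-5,7-dihydroxychroman-4-one | CC(C)=CCC[C@H](C)/C=C/c1c(O)cc2c(c1O)C(=O)C[C@@H](c1ccc(O)c(O)c1)O2 | target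

Total step count: 9. Longest linear sequence: 6 steps (steps 1, 2, 4, 5, 8, 9).

Steps most likely to fail

Step 8. The organolithium 13 may act as a base toward H8 or the N-methoxy group of the hindered amide instead of adding to C4, or may lose lithium oxide to a styrene before it adds. The tetrahedral adduct may also collapse before ring closure, so that the freed ketone enolises under the amide base, with retro-aldol cleavage or β-elimination of O1 and erosion of C2. The fallback lowers the oxidation level of C4 and separates the two bond formations. It sets out from 7 and 12. Lithiation of 7 (LiN(i-Pr)2, THF, −78 °C) and quench with DMF should give 6-fluoro-2,4-bis(methoxymethoxy)-3-[(1E,3S)-3,7-dimethylocta-1,6-dien-1-yl]benzaldehyde F1. Reagent 13, made from 12 as in step 8, should add to this aldehyde at −78 °C much faster than any proton transfer and give, after aqueous quench, (3S)-3-[3,4-bis(methoxymethoxy)phenyl]-1-{6-fluoro-2,4-bis(methoxymethoxy)-3-[(1E,3S)-3,7-dimethylocta-1,6-dien-1-yl]phenyl}propane-1,3-diol F2 as both C1 epimers. Lithium 2,2,6,6-tetramethylpiperidide (3.3 equiv, THF, −78 to −20 °C) should then take the dialkoxide through the same C8–C8a aryne, with no carbonyl group in the flask, to (2S)-2-[3,4-bis(methoxymethoxy)phenyl]-6-[(1E,3S)-3,7-dimethylocta-1,6-dien-1-yl]-5,7-bis(methoxymethoxy)chroman-4-ol F3. Oxidation with Dess–Martin periodinane and NaHCO3 in CH2Cl2 returns to the route at 17, one step longer.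

Step 4. Oxidative addition and carbene insertion at the doubly ortho-substituted aryl iodide may be slow, so that the diazoalkane is lost by Bamford–Stevens decomposition or azine formation. The new double bond may also migrate by re-addition of a palladium hydride. The fallback is a Mizoroki–Heck reaction that sets out from 3 and commercial (S)-3,7-dimethylocta-1,6-diene ((S)-β-citronellene, C=C[C@@H](C)CCC=C(C)C) with Pd(OAc)2, n-Bu4NCl and NaHCO3 in DMF at 80 °C. Insertion into the monosubstituted alkene and β-hydride elimination toward the benzylic position should give 7 directly, where the route is rejoined. This fallback makes no new compound (F0).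

Step 9. Adventitious triflic acid or the Lewis acid may isomerise the ortho-hydroxystyrene to a quinone methide that the C6''–C7'' alkene traps, or may open ring C. The fallback changes the protecting group to 1-ethoxyethyl acetals, which leave under pyridinium tosylate buffer. It sets out from 2 and 10 and returns at 19.
- Ring A: 2 with ethyl vinyl ether and catalytic PPTS in CH2Cl2 should give 1,3-bis(1-ethoxyethoxy)-5-fluoro-2-iodobenzene F4. Coupling with 5 as in step 4 should give 1,3-bis(1-ethoxyethoxy)-5-fluoro-2-[(1E,3S)-3,7-dimethylocta-1,6-dien-1-yl]benzene F5. Lithiation and carbamoylation as in step 5 should give 2,4-bis(1-ethoxyethoxy)-6-fluoro-N-methoxy-N-methyl-3-[(1E,3S)-3,7-dimethylocta-1,6-dien-1-yl]benzamide F6.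
- Ring B: 10 with ethyl vinyl ether and PPTS should give 1-[3,4-bis(1-ethoxyethoxy)phenyl]-2-chloroethan-1-one F7. Reduction as in step 7 should give (1R)-1-[3,4-bis(1-ethoxyethoxy)phenyl]-2-chloroethan-1-ol F8.
- Endgame: the sequence of step 8, with aqueous NH4Cl as quench, should give (2S)-2-[3,4-bis(1-ethoxyethoxy)phenyl]-5,7-bis(1-ethoxyethoxy)-6-[(1E,3S)-3,7-dimethylocta-1,6-dien-1-yl]chroman-4-one F9. Catalytic PPTS in MeOH at rt should then release 19.
- The acetal carbons are mixtures of both configurations throughout.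

Further compounds
F1 | step 8 | 6-fluoro-2,4-bis(methoxymethoxy)-3-[(1E,3S)-3,7-dimethylocta-1,6-dien-1-yl]benzaldehyde | CC(C)=CCC[C@H](C)/C=C/c1c(OCOC)cc(F)c(C=O)c1OCOC
F2 | step 8 | (3S)-3-[3,4-bis(methoxymethoxy)phenyl]-1-{6-fluoro-2,4-bis(methoxymethoxy)-3-[(1E,3S)-3,7-dimethylocta-1,6-dien-1-yl]phenyl}propane-1,3-diol (both C1 epimers) | CC(C)=CCC[C@H](C)/C=C/c1c(OCOC)cc(F)c(C(O)C[C@@H](c2ccc(OCOC)c(OCOC)c2)O)c1OCOC
F3 | step 8 | (2S)-2-[3,4-bis(methoxymethoxy)phenyl]-6-[(1E,3S)-3,7-dimethylocta-1,6-dien-1-yl]-5,7-bis(methoxymethoxy)chroman-4-ol (both C4 epimers) | CC(C)=CCC[C@H](C)/C=C/c1c(OCOC)cc2c(c1OCOC)C(O)C[C@@H](c1ccc(OCOC)c(OCOC)c1)O2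
F0 | step 4 | none | none
F4 | step 9 | 1,3-bis(1-ethoxyethoxy)-5-fluoro-2-iodobenzene (acetal centres unassigned) | CCOC(C)Oc1cc(F)cc(OC(C)OCC)c1I
F5 | step 9 | 1,3-bis(1-ethoxyethoxy)-5-fluoro-2-[(1E,3S)-3,7-dimethylocta-1,6-dien-1-yl]benzene (acetal centres unassigned) | CC(C)=CCC[C@H](C)/C=C/c1c(OC(C)OCC)cc(F)cc1OC(C)OCC
F6 | step 9 | 2,4-bis(1-ethoxyethoxy)-6-fluoro-N-methoxy-N-methyl-3-[(1E,3S)-3,7-dimethylocta-1,6-dien-1-yl]benzamide (acetal centres unassigned) | CC(C)=CCC[C@H](C)/C=C/c1c(OC(C)OCC)cc(F)c(C(=O)N(C)OC)c1OC(C)OCC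
F7 | step 9 | 1-[3,4-bis(1-ethoxyethoxy)phenyl]-2-chloroethan-1-one (acetal centres unassigned) | O=C(CCl)c1ccc(OC(C)OCC)c(OC(C)OCC)c1
F8 | step 9 | (1R)-1-[3,4-bis(1-ethoxyethoxy)phenyl]-2-chloroethan-1-ol (acetal centres unassigned) | ClC[C@@H](c1ccc(OC(C)OCC)c(OC(C)OCC)c1)O
F9 | step 9 | (2S)-2-[3,4-bis(1-ethoxyethoxy)phenyl]-5,7-bis(1-ethoxyethoxy)-6-[(1E,3S)-3,7-dimethylocta-1,6-dien-1-yl]chroman-4-one (acetal centres unassigned) | CC(C)=CCC[C@H](C)/C=C/c1c(OC(C)OCC)cc2c(c1OC(C)OCC)C(=O)C[C@@H](c1ccc(OC(C)OCC)c(OC(C)OCC)c1)O2
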